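**Plan**
- Retrosynthesis: the two aryl methyl ethers at C5 and C8 are removed last. Ring B is then cut at C1–C2 and C3–C4, and the side-chain ester at its acyl C–O bond.
- Enabling feature: ring B is a quinone whose C2=C3 unit carries only the side chain (C2) and a hydrogen (C3). Its carbonyl carbons C1 and C4 sit on a 5,8-dioxygenated benzo ring (ring A with C4a/C8a) that has twofold symmetry. C2=C3 is therefore a terminal alkyne, and C1/C4 are the carbonyls of a symmetrical benzocyclobutenedione.
- Forward: ring A is bought. The four-membered ring is fused on by aryne [2+2] and oxidised to the 1,2-dione. Cobalt-mediated insertion of the alkyne expands it to ring B. Oxidative demethylation and reduction give the naphthazarin.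
- Side chain: 4-methylpent-3-enoic acid is joined to trimethylsilylacetylene as an ynone, then reduced, desilylated and acylated.
- Stereochemistry: the single (S) centre is set by ligand-controlled asymmetric transfer hydrogenation of the ynone. Its C–O bond is never broken afterwards.

Key step: step 9

Remark: a naphthazarin is a pair of rapidly interconverting tautomers, so the compound formed in the last step is the target whichever ring is drawn as the quinone; 22 is written as in the target SMILES.

**Route**

Step 1
Reactants: 1 2-bromo-1,4-dimethoxybenzene; 2 1,1-dimethoxyethene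
Product: 5 2,5-dimethoxybicyclo[4.2.0]octa-1,3,5-trien-7-one (3,6-dimethoxybenzocyclobutenone), via 3,6-dimethoxybenzyne 3 (not isolated), via 2,5,7,7-tetramethoxybicyclo[4.2.0]octa-1,3,5-triene 4 (not isolated)
Conditions: NaNH2, THF, reflux; then 1 M HCl, THF, rt
Reagents that add atoms: water, O
Why: NaNH2 removes HBr across C2–C3 of 1 (the only hydrogen ortho to bromine) to give the symmetrical aryne 3, whose [2+2] cycloaddition to the electron-rich ketene acetal 2 gives the benzocyclobutenone ketal 4, and dilute acid in the work-up hydrolyses this ketal to ketone 5 without touching the aryl methyl ethers (aryne [2+2] cycloaddition, ketal hydrolysis).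

Step 2
Reactants: 5 2,5-dimethoxybicyclo[4.2.0]octa-1,3,5-trien-7-one
Product: 6 8,8-dibromo-2,5-dimethoxybicyclo[4.2.0]octa-1,3,5-trien-7-one
Conditions: NBS (2.2 equiv), (PhCO2)2 (cat.), CCl4, reflux
Reagents that add atoms: N-bromosuccinimide, O=C1CCC(=O)N1Br
Why: The ring CH2 of 5 is benzylic as well as alpha to the ketone, so the radical chain of a Wohl–Ziegler bromination should replace both hydrogens, while the arene, deactivated by the acyl group, should resist ring bromination in a non-polar medium.

Step 3
Reactants: 6 8,8-dibromo-2,5-dimethoxybicyclo[4.2.0]octa-1,3,5-trien-7-one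
Product: 7 2,5-dimethoxybicyclo[4.2.0]octa-1,3,5-triene-7,8-dione (3,6-dimethoxybenzocyclobutene-1,2-dione)
Conditions: AgO2CCF3 (2.2 equiv), MeCN/H2O, rt to 50 °C
Reagents that add atoms: water, O
Why: Silver ion pulls bromide from the geminal dibromide, the cation being stabilised by the electron-rich arene, water adds and the bromohydrin collapses with loss of the second bromide to the 1,2-dione (silver-assisted hydrolysis of a gem-dihalide), the aryl methyl ethers being inert.

Step 4
Reactants: 8 4-methylpent-3-enoic acid
Product: 10 N-methoxy-N,4-dimethylpent-3-enamide, via 1-(4-methylpent-3-enoyl)imidazole 9 (not isolated)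
Conditions: 1,1'-carbonyldiimidazole, CH2Cl2, rt; then MeNH(OMe)·HCl, rt
Reagents that add atoms: N,O-dimethylhydroxylamine hydrochloride, CNOC.Cl
Why: Activation as the acyl imidazole 9 and aminolysis under near-neutral conditions gives the Weinreb amide without passing through an acid chloride or ketene that could move the beta,gamma-alkene into conjugation (amide formation via an acyl imidazole).

Step 5
Reactants: 10 N-methoxy-N,4-dimethylpent-3-enamide; 11 trimethylsilylacetylene
Product: 13 6-methyl-1-(trimethylsilyl)hept-5-en-1-yn-3-one, via lithium (trimethylsilyl)acetylide 12 (not isolated)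
Conditions: 11, n-BuLi, THF, −78 °C; then 10, −78 to −20 °C; cold aq. NH4Cl
Reagents that add atoms: none
Why: The lithium acetylide 12 adds once to the Weinreb amide and the chelated tetrahedral adduct survives until the cold buffered quench, so no tertiary alcohol forms and the base-sensitive beta,gamma-unsaturated ynone is released only at work-up (Weinreb ketone synthesis).

Step 6
Reactants: 13 6-methyl-1-(trimethylsilyl)hept-5-en-1-yn-3-one
Product: 14 (S)-6-methyl-1-(trimethylsilyl)hept-5-en-1-yn-3-ol
Conditions: Ru[(S,S)-TsNCHPhCHPhNH](p-cymene) (1 mol %), i-PrOH, rt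
Reagents that add atoms: none
Why: In this Noyori asymmetric transfer hydrogenation the base-free amido ruthenium complex takes hydrogen from 2-propanol and passes hydride and proton to the carbonyl through a six-membered transition state in which the alkynyl group takes the place of the aryl group of an aryl ketone, so the (S,S)-ligand should deliver hydride to the face that gives the (S)-carbinol, while the neutral medium leaves the alkyne, the silyl group and the beta,gamma-alkene in place.

Step 7
Reactants: 14 (S)-6-methyl-1-(trimethylsilyl)hept-5-en-1-yn-3-ol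
Product: 15 (S)-6-methylhept-5-en-1-yn-3-ol
Conditions: K2CO3 (cat.), MeOH, 0 °C to rt
Reagents that add atoms: none
Why: Methoxide attacks silicon and the departing acetylide is protonated by methanol (protiodesilylation of an alkynylsilane), the carbinol stereocenter not being involved.

Step 8
Reactants: 15 (S)-6-methylhept-5-en-1-yn-3-ol; 16 3-methylbutanoyl chloride
Product: 17 (S)-6-methylhept-5-en-1-yn-3-yl 3-methylbutanoate
Conditions: pyridine, DMAP (cat.), CH2Cl2, 0 °C to rt
Reagents that add atoms: none
Why: DMAP-catalysed O-acylation (nucleophilic acyl substitution) forms the ester at oxygen without breaking the C–O bond of the stereocenter, so the (S) configuration is retained.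

Step 9
Reactants: 7 2,5-dimethoxybicyclo[4.2.0]octa-1,3,5-triene-7,8-dione; 17 (S)-6-methylhept-5-en-1-yn-3-yl 3-methylbutanoate
Product: 20 (S)-1-(5,8-dimethoxy-1,4-dioxo-1,4-dihydronaphthalen-2-yl)-4-methylpent-3-en-1-yl 3-methylbutanoate, via chlorobis(triphenylphosphine)(3,6-dimethoxyphthaloyl)cobalt 18 (not isolated), via chloro(dimethylglyoxime)(pyridine)(3,6-dimethoxyphthaloyl)cobalt 19 (not isolated)
Conditions: 7, CoCl(PPh3)3, PhCl, 50 °C; dimethylglyoxime, pyridine, rt; evaporation, Et2O wash of the crude solid; then 17, CoCl2·6H2O, ClCH2CH2Cl, 80 °C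
Reagents that add atoms: none
Why: Monovalent cobalt in CoCl(PPh3)3 inserts oxidatively into the strained bond between the two carbonyl carbons of 7 to give the five-membered phthaloyl complex 18 of trivalent cobalt, and exchange of the phosphines for dimethylglyoxime and pyridine gives the air-stable, more reactive complex 19. With CoCl2·6H2O as Lewis acid a coordination site opens, the terminal alkyne of 17 binds and inserts into one cobalt–acyl bond (forming C1–C2 or C3–C4), and C–C reductive elimination from the seven-membered cobaltacycle forms the other bond and returns monovalent cobalt. This is the known phthaloylcobalt synthesis of 1,4-naphthoquinones from benzocyclobutenediones and alkynes, applied here to a propargylic ester. Ring B is closed by that reductive elimination, a metal-mediated formal [4+2] union of the C(=O)–C4a=C8a–C(=O) unit with the two alkyne carbons, and it arrives directly at the quinone oxidation level. No stereocenter is formed, and the (S) carbinol carbon of 17 is a spectator whose C–O and C–H bonds are not involved. The step needs chemoselectivity for the alkyne over the trisubstituted alkene and the ester, which cobalt–acyl insertion provides because unactivated alkenes do not insert, and it needs no regiocontrol because the twofold symmetry of the 3,6-dimethoxyphthaloyl unit makes both insertion senses give 20.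

Step 10
Reactants: 20 (S)-1-(5,8-dimethoxy-1,4-dioxo-1,4-dihydronaphthalen-2-yl)-4-methylpent-3-en-1-yl 3-methylbutanoate
Product: 22 isovalerylalkannin, (S)-1-(5,8-dihydroxy-1,4-dioxo-1,4-dihydronaphthalen-2-yl)-4-methylpent-3-en-1-yl 3-methylbutanoate, via (S)-4-methyl-1-(1,4,5,8-tetraoxo-1,4,5,8-tetrahydronaphthalen-2-yl)pent-3-en-1-yl 3-methylbutanoate 21 (not isolated)
Conditions: AgO, 6 M HNO3, acetone, rt, 5 min; then Na2S2O4 (1 equiv), H2O/CHCl3, 0 °C
Reagents that add atoms: water, O
Why: AgO in nitric acid oxidises the 5,8-dimethoxy ring to its radical cation, water attacks the two ipso carbons and methanol is lost (oxidative demethylation of a hydroquinone dimethyl ether) to give the diquinone 21, a strong oxidant that one equivalent of dithionite reduces by two electrons to the naphthazarin 22, while the short contact time should spare the trisubstituted alkene and the ester and the stereocenter is not touched.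

**Compound list**

1 | 2-bromo-1,4-dimethoxybenzene | COc1ccc(OC)c(Br)c1 | starting material
2 | 1,1-dimethoxyethene | C=C(OC)OC | starting material
3 | 3,6-dimethoxybenzyne | COC1=CC=C(OC)C#C1 | intermediate
4 | 2,5,7,7-tetramethoxybicyclo[4.2.0]octa-1,3,5-triene | COc1ccc(OC)c2c1CC2(OC)OC | intermediate
5 | 2,5-dimethoxybicyclo[4.2.0]octa-1,3,5-trien-7-one | COc1ccc(OC)c2c1CC2=O | intermediate
6 | 8,8-dibromo-2,5-dimethoxybicyclo[4.2.0]octa-1,3,5-trien-7-one | COc1ccc(OC)c2c1C(=O)C2(Br)Br | intermediate
7 | 2,5-dimethoxybicyclo[4.2.0]octa-1,3,5-triene-7,8-dione (3,6-dimethoxybenzocyclobutene-1,2-dione) | COc1ccc(OC)c2c1C(=O)C2=O | intermediate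
8 | 4-methylpent-3-enoic acid | CC(C)=CCC(=O)O | starting material
9 | 1-(4-methylpent-3-enoyl)imidazole | CC(C)=CCC(=O)n1ccnc1 | intermediate
10 | N-methoxy-N,4-dimethylpent-3-enamide | CC(C)=CCC(=O)N(C)OC | intermediate
11 | trimethylsilylacetylene | C#C[Si](C)(C)C | starting material
12 | lithium (trimethylsilyl)acetylide | [Li+].[C-]#C[Si](C)(C)C | intermediate
13 | 6-methyl-1-(trimethylsilyl)hept-5-en-1-yn-3-one | CC(C)=CCC(=O)C#C[Si](C)(C)C | intermediate
14 | (S)-6-methyl-1-(trimethylsilyl)hept-5-en-1-yn-3-ol | CC(C)=CC[C@H](O)C#C[Si](C)(C)C | intermediate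
15 | (S)-6-methylhept-5-en-1-yn-3-ol | CC(C)=CC[C@H](O)C#C | intermediate
16 | 3-methylbutanoyl chloride | CC(C)CC(Cl)=O | starting material
17 | (S)-6-methylhept-5-en-1-yn-3-yl 3-methylbutanoate | CC(C)=CC[C@H](OC(=O)CC(C)C)C#C | intermediate
18 | chlorobis(triphenylphosphine)(3,6-dimethoxyphthaloyl)cobalt, five-membered cobaltacycle of trivalent cobalt | COc1ccc(OC)c2c1C(=O)[Co-2](Cl)([P+](c1ccccc1)(c1ccccc1)c1ccccc1)([P+](c1ccccc1)(c1ccccc1)c1ccccc1)C2=O | intermediate
19 | chloro(dimethylglyoxime)(pyridine)(3,6-dimethoxyphthaloyl)cobalt, N,N-chelated neutral dimethylglyoxime | COc1ccc(OC)c2c1C(=O)[Co-3]3(Cl)([n+]4ccccc4)([N+](O)=C(C)C(C)=[N+]3O)C2=O | intermediate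
20 | (S)-1-(5,8-dimethoxy-1,4-dioxo-1,4-dihydronaphthalen-2-yl)-4-methylpent-3-en-1-yl 3-methylbutanoate | CC(C)=CC[C@H](OC(=O)CC(C)C)C1=CC(=O)c2c(OC)ccc(OC)c2C1=O | intermediate
21 | (S)-4-methyl-1-(1,4,5,8-tetraoxo-1,4,5,8-tetrahydronaphthalen-2-yl)pent-3-en-1-yl 3-methylbutanoate | CC(C)=CC[C@H](OC(=O)CC(C)C)C1=CC(=O)C2=C(C1=O)C(=O)C=CC2=O | intermediate
22 | isovalerylalkannin, (S)-1-(5,8-dihydroxy-1,4-dioxo-1,4-dihydronaphthalen-2-yl)-4-methylpent-3-en-1-yl 3-methylbutanoate | CC(C)=CC[C@H](OC(=O)CC(C)C)C1=CC(=O)c2c(O)ccc(O)c2C1=O | target

**Step count and risks**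

Total steps: 10. Longest linear sequence: 7 steps (steps 4 to 10, from 8 to 22). The dione branch (steps 1 to 3) joins at step 9.

Most likely to fail:

1. Step 9. The propargylic acyloxy group may ionise or rearrange to an allenyl ester under the Lewis acid at 80 °C. The ester carbonyl may also chelate cobalt after alkyne binding and stall insertion, so that the alkyne is consumed without ring closure. The fallback moves the esterification behind the ring expansion and sets out from 15. Silylation (TBSCl, imidazole, DMF) should give (S)-tert-butyldimethyl[(6-methylhept-5-en-1-yn-3-yl)oxy]silane F1. The same cobalt sequence from 7 through 18 and 19, with F1 as the alkyne, should give (S)-2-[1-(tert-butyldimethylsilyloxy)-4-methylpent-3-en-1-yl]-5,8-dimethoxynaphthalene-1,4-dione F2. HF·pyridine in THF should then free (S)-2-(1-hydroxy-4-methylpent-3-en-1-yl)-5,8-dimethoxynaphthalene-1,4-dione F3. Acylation with 16 (pyridine, DMAP, CH2Cl2) comes back to the route at 20.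

2. Step 10. The AgO/HNO3 medium may oxidise or hydrate the trisubstituted alkene. Any excess of dithionite may reduce the naphthazarin further to its leuco form, which expels the acyloxy group through a quinone methide. The fallback sets out from 20 and removes the methyl groups from a ring made temporarily electron-poor. Reductive acetylation (Zn dust, Ac2O, pyridine, rt), which traps the hydroquinone as it forms, should give (S)-1-(1,4-diacetoxy-5,8-dimethoxynaphthalen-2-yl)-4-methylpent-3-en-1-yl 3-methylbutanoate F4. (NH4)2Ce(NO3)6 in MeCN/H2O at 0 °C should oxidise only the dimethoxy ring, the diacetoxy ring being deactivated, to (S)-1-(1,4-diacetoxy-5,8-dioxo-5,8-dihydronaphthalen-2-yl)-4-methylpent-3-en-1-yl 3-methylbutanoate F5. Brief methanolysis (KHCO3, MeOH, 0 °C) should cleave the two aryl acetates, which are far more labile than the secondary alkyl isovalerate. The naphthazarin set free is the tautomeric form of 22, where the fallback comes back to the route.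

3. Step 6. The beta,gamma-alkene of 13 may migrate into conjugation with the ynone before hydride transfer, and discrimination between the alkynyl and the CH2 flank may be incomplete. The fallback sets the carbinol by reagent-controlled allylboration and installs the trisubstituted alkene afterwards, so that no beta,gamma-unsaturated ketone is handled. It sets out from 11. Lithiation and formylation (n-BuLi, then DMF, THF, −78 °C, buffered quench) should give 3-(trimethylsilyl)prop-2-ynal F6. Brown allylation with (−)-Ipc2B(CH2CH=CH2), made from (−)-Ipc2BOMe and CH2=CHCH2MgBr, in Et2O at −78 °C with NaBO3 work-up should give (S)-1-(trimethylsilyl)hex-5-en-1-yn-3-ol F7. Cross-metathesis with excess 2-methylbut-2-ene (second-generation Grubbs catalyst RuCl2(=CHPh)(PCy3)(NHC), NHC = 1,3-dimesitylimidazolidin-2-ylidene, CH2Cl2, 40 °C) should exchange the terminal CH2 for CMe2 and comes back to the route at 14.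

**Further compounds**

F1 | step 9 | (S)-tert-butyldimethyl[(6-methylhept-5-en-1-yn-3-yl)oxy]silane | CC(C)=CC[C@H](O[Si](C)(C)C(C)(C)C)C#C
F2 | step 9 | (S)-2-[1-(tert-butyldimethylsilyloxy)-4-methylpent-3-en-1-yl]-5,8-dimethoxynaphthalene-1,4-dione | CC(C)=CC[C@H](O[Si](C)(C)C(C)(C)C)C1=CC(=O)c2c(OC)ccc(OC)c2C1=O
F3 | step 9 | (S)-2-(1-hydroxy-4-methylpent-3-en-1-yl)-5,8-dimethoxynaphthalene-1,4-dione | CC(C)=CC[C@H](O)C1=CC(=O)c2c(OC)ccc(OC)c2C1=O
F4 | step 10 | (S)-1-(1,4-diacetoxy-5,8-dimethoxynaphthalen-2-yl)-4-methylpent-3-en-1-yl 3-methylbutanoate | CC(C)=CC[C@H](OC(=O)CC(C)C)c1cc(OC(C)=O)c2c(OC)ccc(OC)c2c1OC(C)=O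
F5 | step 10 | (S)-1-(1,4-diacetoxy-5,8-dioxo-5,8-dihydronaphthalen-2-yl)-4-methylpent-3-en-1-yl 3-methylbutanoate | CC(C)=CC[C@H](OC(=O)CC(C)C)c1cc(OC(C)=O)c2C(=O)C=CC(=O)c2c1OC(C)=O
F6 | step 6 | 3-(trimethylsilyl)prop-2-ynal | C[Si](C)(C)C#CC=O
F7 | step 6 | (S)-1-(trimethylsilyl)hex-5-en-1-yn-3-ol | C=CC[C@H](O)C#C[Si](C)(C)C
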